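A direct plan would make the C-a–C-b bond first, in the symmetric diester A1, by a double Johnson–Claisen rearrangement of a dienediol, and would build both quinolones on it with N-methylisatoic anhydride to reach the meso bis-quinolone A2.
After allyl protection of both enols, one of the two enantiotopic 2-methylprop-1-enyl groups would be epoxidised with a Shi ketone (mono-epoxide A3), and deallylation would give the hydroxyisopropyl dihydrofuran A4.
An acid-induced oxiranium ring expansion of A4 would close both pyrans at the very end.
Weak step 1, the double Claisen rearrangement: it sets C-a against C-b with no facial control, so the meso diastereomer must be separated from the racemic one and much material is lost.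
Weak step 2, the group-selective epoxidation: the catalyst must tell apart two enantiotopic alkenes that differ only by a matched or mismatched relation to the neighbouring centre, and the allyl protection and deprotection around it build nothing.
Weak step 3, the final cation cascade: an oxiranium opening by the enol has to win against E1 loss and against cyclisation of the acid-sensitive 2-methylprop-1-enyl group in the fully assembled molecule.

**Retrosynthetic overview**
Labels: quinolone A bears C-a (the carbon with the 2-methylprop-1-enyl group) on C3 and the ring-A oxygen on C4; quinolone B bears C-b on C3 and the ring-B oxygen on C4; C-c is the O-bearing ring-fusion carbon and C-q the CMe2 carbon.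
The cis-fused pyrano[3,2-c]pyran (ring A: O–C4(A)=C3(A)–C-a–C-b–C-c; ring B: O–C4(B)=C3(B)–C-b–C-c–C-q) is read as a rotenoid-type core: the C-a–alkenyl bond is cut last (SN1 alkenylation of a C-a cation) and C-a is carried as a carbonyl group that is not in the target.
Ring A is then cut at C-a–C-b and at the aryl ether bond O–C4(A): a 4-pyranone annulation joins the ring-B ketone 6 (from N-methylflindersine) with a 4-chloroquinolone-3-carbonyl chloride, so both halves come from 4-hydroxy-1-methylquinolin-2(1H)-one and the ring-A oxygen is the former ketone oxygen.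
Ring order: ring B (step 1), then ring A (step 5); the stereocentres follow, C-b and C-c together by dynamic kinetic transfer hydrogenation of the labile ketone, C-a last from the convex face.
The design has no symmetric intermediate, no desymmetrisation and no protecting group, and the acid-sensitive alkene enters in the final step.

Key step: step 5

Assumption: the sense of induction in step 7 is taken from aryl alkyl ketones, where the (S,S)-configured catalyst gives the (S)-carbinol with the (hetero)aryl ring in the aryl position; the enantiomeric catalyst would be used if the sense were opposite.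

**Route**

Step 1
Reactants: 1 4-hydroxy-1-methylquinolin-2(1H)-one; 2 3-methylbut-2-enal
Product: 4 N-methylflindersine (2,2,6-trimethyl-2,6-dihydro-5H-pyrano[3,2-c]quinolin-5-one), via 1-oxatriene 3 (not isolated)
Conditions: 2 (1.5 equiv), ethylenediammonium diacetate (10 mol %), MeOH, 65 °C
Reagents that add atoms: none
Why: Knoevenagel condensation at C3 of 1 and oxa-6π electrocyclisation of the 1-oxatriene 3, the standard flindersine synthesis, close ring B (O–C-q bond) and leave the C-b=C-c double bond for step 2; no stereocentre is formed.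

Step 2
Reactants: 4 N-methylflindersine
Product: 6 2,2,6-trimethyl-2H-pyrano[3,2-c]quinoline-3,5(4H,6H)-dione (ring-B ketone), via epoxide 5 (not isolated)
Conditions: dimethyldioxirane (1.2 equiv), acetone, 0 °C; evaporate; InCl3 (5 mol %), THF, 23 °C
Reagents that add atoms: dimethyldioxirane, CC1(C)OO1
Why: Epoxidation of the electron-rich chromene-type double bond by the neutral dioxirane, then Lewis-acid Meinwald rearrangement, in which the epoxide opens at C-b to the cation stabilised by the 4-alkoxyquinolone and a 1,2-hydride shift from C-c gives the C-c ketone (as chromene oxides give chroman-3-ones), so that C-b becomes the only enolisable position and the oxygen on C-c is in place.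

Step 3
Reactants: 1 4-hydroxy-1-methylquinolin-2(1H)-one
Product: 7 4-chloro-1-methyl-2-oxo-1,2-dihydroquinoline-3-carbaldehyde
Conditions: POCl3 (4 equiv), DMF, 0 → 90 °C; ice water, NaOAc
Reagents that add atoms: N,N-dimethylformamide, CN(C)C=O; phosphoryl chloride, O=P(Cl)(Cl)Cl; water, O
Why: Vilsmeier–Haack reaction, which formylates C3 and converts the vinylogous acid hydroxyl on C4 into chloride in the same operation, as known for 4-hydroxyquinolin-2-ones.

Step 4
Reactants: 7 4-chloro-1-methyl-2-oxo-1,2-dihydroquinoline-3-carbaldehyde
Product: 8 4-chloro-1-methyl-2-oxo-1,2-dihydroquinoline-3-carboxylic acid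
Conditions: NaClO2 (3 equiv), NaH2PO4, 2-methylbut-2-ene, tBuOH–THF–H2O, 0 → 23 °C
Reagents that add atoms: sodium chlorite, [Na+].[O-]Cl=O
Why: Pinnick oxidation takes the aldehyde to the acid under buffered, non-nucleophilic conditions that should spare the C4 chloride, a vinylogous acyl chloride.

Step 5
Reactants: 6 ring-B ketone; 8 4-chloro-1-methyl-2-oxo-1,2-dihydroquinoline-3-carboxylic acid
Product: 11 hexacyclic 4-pyranone (C-a as carbonyl; C-b=C-c double bond; achiral), via acid chloride 9 (not isolated), via lithium diketonate 10 (not isolated)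
Conditions: 8, (COCl)2 (1.5 equiv), DMF (cat.), CH2Cl2, 0 → 23 °C, evaporate; 6, LiN(SiMe3)2 (2.2 equiv), THF, −78 °C; then 9, −78 → 50 °C
Reagents that add atoms: none
Why: The lithium enolate of 6 (only C-b can be deprotonated, C-q being quaternary) is C-acylated by the acid chloride 9 at −78 °C, which forms the C-a–C-b bond; the second equivalent of base gives the diketonate 10, and on warming its C-c enolate oxygen attacks C4 of quinolone A in a 6-endo-trig addition–elimination (intramolecular SNAr at a vinylogous acyl chloride) that expels chloride and closes ring A as a 4-pyranone. The closest known reaction type is the one-pot chromone synthesis from ketone enolates and 2-halobenzoyl chlorides, which is also the classical C-acylation and cyclisation logic for 6a,12a-dehydrorotenoids. No stereocentre is formed: the flat pyranone with C-a as carbonyl is made on purpose, so that C-b and C-c can be set together in step 7 and C-a last in step 8. The step needs acylation before substitution (the acyl chloride is far more electrophilic than C4–Cl at −78 °C), C- and not O-acylation (lithium enolate; any enol ester should be funnelled to the chelated diketonate by acyl transfer under the excess base), and closure through the C-c oxygen (attack through C-b or through the C-a oxygen would give four-membered rings). In one operation it joins 26 of the 30 carbons and completes the hexacyclic ring system.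

Step 6
Reactants: 11 hexacyclic 4-pyranone
Product: 12 racemic ketone (C-a as carbonyl; C-b–H and C-c–H; cis ring fusion favoured)
Conditions: iBu2AlH (1.3 equiv), THF–PhMe, −78 °C; MeOH, aq. potassium sodium tartrate
Reagents that add atoms: none
Why: Conjugate reduction of the vinylogous ester by the aluminium hydride (the known 1,4-reduction of 6a,12a-dehydrorotenoids to rotenoids) gives the aluminium enolate and on protonation the ketone, whose ring-fusion configuration need not be controlled because C-b (enolisation) and C-c (retro-oxa-Michael reaction through the enone 13) are both labile and are set in step 7.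

Step 7
Reactants: 12 racemic ketone
Product: 14 all-cis alcohol (OH on C-a; C-a S; C-b R; C-c S), via ring-opened enone 13 (not isolated)
Conditions: RuCl[(S,S)-TsDPEN](p-cymene) (2 mol %), HCO2H–Et3N (1:2), EtOAc, 40 °C
Reagents that add atoms: none
Why: Noyori–Ikariya asymmetric transfer hydrogenation with dynamic kinetic resolution: in the amine-rich medium the stereoisomers of 12 interconvert through the enol (C-b) and through the achiral enone 13 (retro-oxa-Michael and oxa-Michael reaction at C-c, the quinolin-4-olate being a good leaving group), the cis-fused ketone is the favoured one as in rotenoids, and the (S,S)-catalyst should reduce only the enantiomer whose convex face (syn to H-b and H-c) is its preferred carbonyl face, so that C-b and C-c are fixed together with C-a (S) and ring A can no longer open.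

Step 8
Reactants: 14 all-cis alcohol; 15 potassium trifluoro(2-methylprop-1-en-1-yl)borate
Product: 17 target CNP0107253.2 (C-a R; C-b S; C-c S), via C-a cation 16 (not isolated)
Conditions: 15 (2 equiv), BF3·OEt2 (3 equiv), CH2Cl2–MeCN, −40 → 0 °C; aq. NaHCO3
Reagents that add atoms: none
Why: SN1 alkenylation of a stabilised benzylic-type cation (known for benzhydryl and chromanyl cations with alkenyl trifluoroborates): BF3 ionises the C-a hydroxyl to the vinylogous oxocarbenium ion 16, and the borate attacks with its boron-bearing carbon (β-boryl cation, then loss of boron) from the convex face anti to ring B, whose bonds C-b–C3(B) and C-c–C-q shield the other face, which places the 2-methylprop-1-enyl group trans to C3(B) and cis to H-b, i.e. C-a (R), and brings in the acid-sensitive alkene only at the end.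

**Compound list**
1 | 4-hydroxy-1-methylquinolin-2(1H)-one | Cn1c(=O)cc(O)c2ccccc21 | starting material
2 | 3-methylbut-2-enal | CC(C)=CC=O | starting material
3 | 1-methyl-3-(3-methylbut-2-en-1-ylidene)quinoline-2,4(1H,3H)-dione (1-oxatriene) | CC(C)=CC=C1C(=O)c2ccccc2N(C)C1=O | intermediate
4 | N-methylflindersine (2,2,6-trimethyl-2,6-dihydro-5H-pyrano[3,2-c]quinolin-5-one) | CC1(C)C=Cc2c(O1)c1ccccc1n(C)c2=O | intermediate
5 | 3,4-epoxy-2,2,6-trimethyl-3,4-dihydro-2H-pyrano[3,2-c]quinolin-5(6H)-one (racemic cis-fused epoxide; configuration lost in the same flask) | CC1(C)Oc2c3ccccc3n(C)c(=O)c2C2OC12 | intermediate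
6 | 2,2,6-trimethyl-2H-pyrano[3,2-c]quinoline-3,5(4H,6H)-dione (ring-B ketone; C-c carbonyl, C-b methylene) | CC1(C)Oc2c(CC1=O)c(=O)n(C)c1ccccc21 | intermediate
7 | 4-chloro-1-methyl-2-oxo-1,2-dihydroquinoline-3-carbaldehyde | Cn1c(=O)c(C=O)c(Cl)c2ccccc21 | intermediate
8 | 4-chloro-1-methyl-2-oxo-1,2-dihydroquinoline-3-carboxylic acid | Cn1c(=O)c(C(=O)O)c(Cl)c2ccccc21 | intermediate
9 | 4-chloro-1-methyl-2-oxo-1,2-dihydroquinoline-3-carbonyl chloride | Cn1c(=O)c(C(=O)Cl)c(Cl)c2ccccc21 | intermediate
10 | lithium enolate of 4-[(4-chloro-1-methyl-2-oxo-1,2-dihydroquinolin-3-yl)carbonyl]-2,2,6-trimethyl-2H-pyrano[3,2-c]quinoline-3,5(4H,6H)-dione (diketonate; O− on C-c) | [Li+].CC1(C)Oc2c(C(C(=O)c3c(Cl)c4ccccc4n(C)c3=O)=C1[O-])c(=O)n(C)c1ccccc21 | intermediate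
11 | hexacyclic 4-pyranone: ring A is a 4-pyranone (C-a = C=O, C-b=C-c double bond, ring oxygen between C-c and C4 of quinolone A) fused to the 2,2-dimethyl-2H-pyran of N-methylflindersine (ring B) at C-b–C-c; achiral | O=C1c2c(c3ccccc3n(C)c2=O)OC2=C1c1c(c3ccccc3n(C)c1=O)OC2(C)C | intermediate
12 | ketone: the hexacycle of the target with C-a as C=O, C-b–H and C-c–H; racemic, cis ring fusion (C-b S, C-c S and its enantiomer), in equilibrium with the trans epimer | O=C1c2c(c3ccccc3n(C)c2=O)O[C@H]2[C@@H]1c1c(c3ccccc3n(C)c1=O)OC2(C)C.O=C1c2c(c3ccccc3n(C)c2=O)O[C@@H]2[C@H]1c1c(c3ccccc3n(C)c1=O)OC2(C)C | intermediate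
13 | 4-[(4-hydroxy-1-methyl-2-oxo-1,2-dihydroquinolin-3-yl)carbonyl]-2,2,6-trimethyl-2,6-dihydro-5H-pyrano[3,2-c]quinolin-5-one (achiral ring-opened enone) | CC1(C)C=C(C(=O)c2c(O)c3ccccc3n(C)c2=O)c2c(O1)c1ccccc1n(C)c2=O | intermediate
14 | all-cis alcohol: the cis-fused hexacycle of the target with OH on C-a cis to C3(B) (H-a, H-b and H-c on one face); C-a S, C-b R, C-c S | O[C@@H]1c2c(c3ccccc3n(C)c2=O)O[C@H]2[C@@H]1c1c(c3ccccc3n(C)c1=O)OC2(C)C | intermediate
15 | potassium trifluoro(2-methylprop-1-en-1-yl)borate | [K+].CC(C)=C[B-](F)(F)F | starting material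
16 | C-a cation of the cis-fused hexacycle (vinylogous oxocarbenium ion), hydroxytrifluoroborate counter-ion | O[B-](F)(F)F.[CH+]1c2c(c3ccccc3n(C)c2=O)O[C@H]2[C@@H]1c1c(c3ccccc3n(C)c1=O)OC2(C)C | intermediate
17 | target CNP0107253.2: cis-fused bis(N-methylpyrano[3,2-c]quinolin-5-one) with the 2-methylprop-1-enyl group on C-a trans to C3(B); C-a R, C-b S, C-c S | CC(C)=C[C@H]1c2c(c3ccccc3n(C)c2=O)O[C@H]2[C@@H]1c1c(c3ccccc3n(C)c1=O)OC2(C)C | target

Total step count: 8. Longest linear sequence: 6 steps (steps 1, 2, 5, 6, 7, 8); steps 3 and 4 form the second branch.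

**Steps most likely to fail**

Step 7 (dynamic kinetic transfer hydrogenation). Racemisation of 12 through the enone 13 may be slower than reduction, the catalyst may not distinguish the enantiomers well enough, or 13 may be drained by its own conjugate reduction. The fallback replaces asymmetric catalysis by resolution: setting out from 11, NaBH4 (THF–EtOH, 0 °C; 1,4- then 1,2-reduction, the known way from dehydrorotenoids to cis-fused alcohols) should give in one operation the racemic all-cis alcohol F1, and chromatography on a chiral stationary phase separates 14 from its enantiomer F2; the route is rejoined at 14.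

Step 5 (pyranone annulation). The enolate may be O-acylated without acyl transfer, or may attack C4 of 9 before acylation and so lead to the isomeric 2-pyranone. The fallback makes the union as a [4+2] cycloaddition instead: setting out from 6, condensation with pyrrolidine (TsOH cat., PhMe, water separator) gives the enamine 2,2,6-trimethyl-3-(pyrrolidin-1-yl)-2,6-dihydro-5H-pyrano[3,2-c]quinolin-5-one F3. Heating F3 with commercial ethyl 4-hydroxy-1-methyl-2-oxo-1,2-dihydroquinoline-3-carboxylate in xylene (140 °C, ethanol distilled off) generates the α-oxoketene 1-methyl-3-(oxomethylidene)quinoline-2,4(1H,3H)-dione F4. Its heterodiene O=C4(A)–C3(A)=C-a adds across C-b=C-c of F3 (C-a to C-b, O to C-c) to the aminal cycloadduct F5, which loses pyrrolidine to give 11, where the route is rejoined. This variant uses no halide and closes ring A at O–C-c.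

Step 8 (alkenylation of the C-a cation). The borate may be too weak a nucleophile, so that the cation 16 is lost by elimination of H-b or by a 1,2-hydride shift from C-b, or facial selectivity may be incomplete. The fallback uses a stronger π-nucleophile and moves the double bond afterwards: setting out from 14, BF3·OEt2 and (2-methylallyl)trimethylsilane (Hosomi–Sakurai allylation, same convex-face attack, CH2Cl2, −78 °C) give the C-a 2-methylprop-2-en-1-yl compound F6. Migration of the 1,1-disubstituted double bond into the trisubstituted position with RuHCl(CO)(PPh3)3 (cat., PhMe, 80 °C) then gives 17.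

Further compounds
F1 | step 7 | racemic all-cis alcohol (14 and its enantiomer, 1:1) | O[C@@H]1c2c(c3ccccc3n(C)c2=O)O[C@H]2[C@@H]1c1c(c3ccccc3n(C)c1=O)OC2(C)C.O[C@H]1c2c(c3ccccc3n(C)c2=O)O[C@@H]2[C@H]1c1c(c3ccccc3n(C)c1=O)OC2(C)C
F2 | step 7 | enantiomer of 14 (C-a R, C-b S, C-c R) | O[C@H]1c2c(c3ccccc3n(C)c2=O)O[C@@H]2[C@H]1c1c(c3ccccc3n(C)c1=O)OC2(C)C
F3 | step 5 | 2,2,6-trimethyl-3-(pyrrolidin-1-yl)-2,6-dihydro-5H-pyrano[3,2-c]quinolin-5-one (enamine of 6) | CC1(C)Oc2c(C=C1N1CCCC1)c(=O)n(C)c1ccccc21
F4 | step 5 | 1-methyl-3-(oxomethylidene)quinoline-2,4(1H,3H)-dione (α-oxoketene) | O=C=C1C(=O)c2ccccc2N(C)C1=O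
F5 | step 5 | aminal cycloadduct: hexacycle with C-a as C=O, C-b–H and a pyrrolidin-1-yl group on C-c (racemic) | O=C1c2c(c3ccccc3n(C)c2=O)OC2(N3CCCC3)C1c1c(c3ccccc3n(C)c1=O)OC2(C)C
F6 | step 8 | C-a 2-methylprop-2-en-1-yl analogue of the target (C-a R, C-b S, C-c S) | CC(=C)C[C@H]1c2c(c3ccccc3n(C)c2=O)O[C@H]2[C@@H]1c1c(c3ccccc3n(C)c1=O)OC2(C)C
A1 | direct plan | diethyl (3R,4S)-3,4-bis(2-methylprop-1-en-1-yl)hexanedioate (meso) | CCOC(=O)C[C@@H](C=C(C)C)[C@@H](C=C(C)C)CC(=O)OCC
A2 | direct plan | 3,3'-[(4R,5S)-2,7-dimethylocta-2,6-diene-4,5-diyl]bis(4-hydroxy-1-methylquinolin-2(1H)-one) (meso) | CC(C)=C[C@@H](c1c(O)c2ccccc2n(C)c1=O)[C@H](C=C(C)C)c1c(O)c2ccccc2n(C)c1=O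
A3 | direct plan | 3,3'-[(1S,2R)-1-[(2S)-3,3-dimethyloxiran-2-yl]-4-methylpent-3-ene-1,2-diyl]bis[1-methyl-4-(prop-2-en-1-yloxy)quinolin-2(1H)-one] | CC(C)=C[C@@H](c1c(OCC=C)c2ccccc2n(C)c1=O)[C@H]([C@@H]1OC1(C)C)c1c(OCC=C)c2ccccc2n(C)c1=O
A4 | direct plan | (2R,3S)-2-(2-hydroxypropan-2-yl)-3-[(1R)-1-(4-hydroxy-1-methyl-2-oxo-1,2-dihydroquinolin-3-yl)-3-methylbut-2-en-1-yl]-5-methyl-2,3-dihydrofuro[3,2-c]quinolin-4(5H)-one | CC(C)=C[C@@H](c1c(O)c2ccccc2n(C)c1=O)[C@H]1c2c(c3ccccc3n(C)c2=O)O[C@H]1C(C)(C)O
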